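## Retrosynthetic overview

- 19 ⇐ 18 (three Si–O bonds cleaved) ⇐ 17 by threefold Shi epoxidation. The three oxiranes are the only rings made in the route; they close together in step 12 and carry all six stereocentres.
- Feature used: the stereocentres are C4 and C5 of three identical trans-2,3-disubstituted oxiranes, each the distal 4E double bond of a (2Z,4E)-hexa-2,4-dienoate on O1, O2 and O4 of the central benzene ring. O1, O2, O4 and O5 of that ring are equivalent in the parent tetrol.
- 17 ⇐ phenol 16 + acid 5; 16 ⇐ diester 15 (loss of the 4-methoxybenzyl group); 15 ⇐ hydroquinone 14 + two molecules of 5; 5 ⇐ crotonaldehyde by Still–Gennari olefination.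
- 14 ⇐ quinone 10 by mono-hydrolysis, O-silylation and quinone hydrogenation, which sorts the four core oxygens into one silyl ether, one 4-methoxybenzyl ether and two hydroxy groups; 10 ⇐ bromanil (C–O bonds by alkoxy-debromination, C–C bonds by double Suzuki coupling with boronate 7).

Key step: step 12

Remark: because the four core oxygens are equivalent, a shift of a silyl or acyl group between neighbouring oxygens in steps 9 to 11 and 13 still leads to the same triester 17 and the same target 19. Steps that act at two or three equivalent sites (4, 5, 9, 12, 13) pass through partly reacted species that are driven on and not counted as compounds. The L-ketone of step 12 is taken as available, bought or made from L-sorbose by the known sequence.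

## Route

Step 1
Reactants: 1 (E)-but-2-enal; 2 methyl bis(2,2,2-trifluoroethyl)phosphonoacetate
Product: 3 methyl (2Z,4E)-hexa-2,4-dienoate
Conditions: KN(SiMe3)2, 18-crown-6, THF, −78 °C
Reagents that add atoms: none
Why: Still–Gennari olefination, in which the electron-poor bis(trifluoroethyl) phosphonate anion with its potassium ion held by the crown ether eliminates quickly from the kinetic adduct and so should give the 2Z double bond, while the E double bond of the aldehyde is carried over as C4=C5.

Step 2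
Reactants: 3 methyl (2Z,4E)-hexa-2,4-dienoate
Product: 5 (2Z,4E)-hexa-2,4-dienoic acid, via lithium (2Z,4E)-hexa-2,4-dienoate 4 (not isolated)
Conditions: LiOH, THF/H2O, 0 °C to rt; then 1 M HCl to pH 3, 0 °C
Reagents that add atoms: lithium hydroxide [Li+].[OH-]
Why: Saponification of an unhindered methyl ester by acyl–oxygen cleavage, which at low temperature should leave both double-bond geometries untouched, the acid being kept cold, dark and in solution until use.

Step 3
Reactants: 6 4-(4,4,5,5-tetramethyl-1,3,2-dioxaborolan-2-yl)phenol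
Product: 7 triisopropyl[4-(4,4,5,5-tetramethyl-1,3,2-dioxaborolan-2-yl)phenoxy]silane
Conditions: iPr3SiCl, imidazole, DMF, rt
Reagents that add atoms: chlorotriisopropylsilane CC(C)[Si](Cl)(C(C)C)C(C)C
Why: Imidazole-promoted O-silylation of a phenol, to which the pinacol boronate is inert, so the outer phenols are masked before they can compete in the later acylations.

Step 4
Reactants: 8 2,3,5,6-tetrabromo-1,4-benzoquinone (bromanil)
Product: 9 2,5-dibromo-3,6-bis[(4-methoxybenzyl)oxy]-1,4-benzoquinone
Conditions: 4-MeOC6H4CH2OH (2.1 equiv), Cs2CO3, MeCN, 0 °C to rt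
Reagents that add atoms: 4-methoxybenzyl alcohol COc1ccc(CO)cc1
Why: Twofold addition–elimination (nucleophilic vinylic substitution) of the kind by which haloanils give 2,5-dialkoxy-3,6-dihaloquinones, the first alkoxy group deactivating the carbonyl group it is conjugated with, which should send the second to the para-related carbon and stop further exchange.

Step 5
Reactants: 9 2,5-dibromo-3,6-bis[(4-methoxybenzyl)oxy]-1,4-benzoquinone; 7 triisopropyl[4-(4,4,5,5-tetramethyl-1,3,2-dioxaborolan-2-yl)phenoxy]silane (2.4 equiv)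
Product: 10 2,5-bis[(4-methoxybenzyl)oxy]-3,6-bis[4-(triisopropylsilyloxy)phenyl]-1,4-benzoquinone
Conditions: PdCl2(dppf)·CH2Cl2 (cat.; dppf = 1,1'-bis(diphenylphosphino)ferrocene), K3PO4, toluene/H2O, 80 °C
Reagents that add atoms: none
Why: Double Suzuki–Miyaura coupling, in which the C–Br bonds of the bromoquinone add readily to zerovalent palladium as in the corresponding dimethoxy dibromoquinone, and phosphate in a two-phase medium should spare the vinylogous esters and the aryl silyl ethers.

Step 6
Reactants: 10 2,5-bis[(4-methoxybenzyl)oxy]-3,6-bis[4-(triisopropylsilyloxy)phenyl]-1,4-benzoquinone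
Product: 12 2-hydroxy-5-[(4-methoxybenzyl)oxy]-3,6-bis[4-(triisopropylsilyloxy)phenyl]-1,4-benzoquinone, via sodium quinonolate 11 (not isolated)
Conditions: NaOH (1.05 equiv), THF/H2O, 0 °C; then 0.5 M HCl to pH 3
Reagents that add atoms: sodium hydroxide [Na+].[OH-]
Why: Hydrolysis of a vinylogous ester by conjugate addition–elimination, after which the delocalised quinonolate anion is far less electrophilic at its remaining alkoxy-bearing carbon, so one equivalent of hydroxide should remove exactly one 4-methoxybenzyl group and mark one of the four core oxygens.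

Step 7
Reactants: 12 2-hydroxy-5-[(4-methoxybenzyl)oxy]-3,6-bis[4-(triisopropylsilyloxy)phenyl]-1,4-benzoquinone
Product: 13 2-[(4-methoxybenzyl)oxy]-5-(triisopropylsilyloxy)-3,6-bis[4-(triisopropylsilyloxy)phenyl]-1,4-benzoquinone
Conditions: iPr3SiOTf, 2,6-lutidine, CH2Cl2, −78 to 0 °C; dry filtration through silica, used at once
Reagents that add atoms: triisopropylsilyl trifluoromethanesulfonate CC(C)[Si](OS(=O)(=O)C(F)(F)F)(C(C)C)C(C)C
Why: O-silylation of an acidic enol (vinylogous acid) with a silyl triflate, giving a moisture-sensitive vinylogous silyl ester that is carried straight into the reduction, where it becomes a stable aryl silyl ether.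

Step 8
Reactants: 13 2-[(4-methoxybenzyl)oxy]-5-(triisopropylsilyloxy)-3,6-bis[4-(triisopropylsilyloxy)phenyl]-1,4-benzoquinone
Product: 14 2-[(4-methoxybenzyl)oxy]-5-(triisopropylsilyloxy)-3,6-bis[4-(triisopropylsilyloxy)phenyl]benzene-1,4-diol
Conditions: H2 (1 atm), Pd/C (10% Pd on carbon), pyridine (0.5 equiv), EtOAc, rt; filtered under Ar, concentrated and used directly
Reagents that add atoms: none
Why: Catalytic hydrogenation of the quinone to the hydroquinone is far faster than ether cleavage and turns the labile vinylogous silyl ester into a robust aryl silyl ether, while pyridine as a catalyst poison is known to suppress hydrogenolysis of phenolic 4-methoxybenzyl ethers, so only the two former carbonyl oxygens (O1 and O4) are freed.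

Step 9
Reactants: 14 2-[(4-methoxybenzyl)oxy]-5-(triisopropylsilyloxy)-3,6-bis[4-(triisopropylsilyloxy)phenyl]benzene-1,4-diol; 5 (2Z,4E)-hexa-2,4-dienoic acid (2.4 equiv)
Product: 15 2-[(4-methoxybenzyl)oxy]-5-(triisopropylsilyloxy)-3,6-bis[4-(triisopropylsilyloxy)phenyl]-1,4-phenylene bis[(2Z,4E)-hexa-2,4-dienoate]
Conditions: DCC (2.6 equiv), 4-(dimethylamino)pyridine (cat.), CH2Cl2, 0 °C, Ar, dark
Reagents that add atoms: none
Why: Steglich esterification of the two hydroquinone hydroxy groups, run cold and with little nucleophilic catalyst to keep the 2Z geometry, on an air-sensitive diol that is kept under argon throughout.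

Step 10
Reactants: 15 2-[(4-methoxybenzyl)oxy]-5-(triisopropylsilyloxy)-3,6-bis[4-(triisopropylsilyloxy)phenyl]-1,4-phenylene bis[(2Z,4E)-hexa-2,4-dienoate]
Product: 16 2-hydroxy-5-(triisopropylsilyloxy)-3,6-bis[4-(triisopropylsilyloxy)phenyl]-1,4-phenylene bis[(2Z,4E)-hexa-2,4-dienoate]
Conditions: CF3CO2H (10 vol%), 1,3-dimethoxybenzene (5 equiv), CH2Cl2, 0 °C
Reagents that add atoms: none
Why: Acid-induced ionisation (SN1) of the aryl 4-methoxybenzyl ether, whose benzylic cation is trapped by 1,3-dimethoxybenzene in a Friedel–Crafts alkylation, under conditions that aryl esters, conjugated dienes and aryl triisopropylsilyl ethers should tolerate and that, unlike hydrogenolysis, leave the double bonds alone.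

Step 11
Reactants: 16 2-hydroxy-5-(triisopropylsilyloxy)-3,6-bis[4-(triisopropylsilyloxy)phenyl]-1,4-phenylene bis[(2Z,4E)-hexa-2,4-dienoate]; 5 (2Z,4E)-hexa-2,4-dienoic acid (1.3 equiv)
Product: 17 5-(triisopropylsilyloxy)-3,6-bis[4-(triisopropylsilyloxy)phenyl]benzene-1,2,4-triyl tris[(2Z,4E)-hexa-2,4-dienoate]
Conditions: DCC (1.4 equiv), 4-(dimethylamino)pyridine (cat.), CH2Cl2, 0 °C, dark
Reagents that add atoms: none
Why: Steglich esterification of the single remaining phenol with one further molecule of acid 5, which completes the three-acyl/one-silyl pattern whichever of the neighbouring oxygens carries the free hydroxy group at that point.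

Step 12
Reactants: 17 5-(triisopropylsilyloxy)-3,6-bis[4-(triisopropylsilyloxy)phenyl]benzene-1,2,4-triyl tris[(2Z,4E)-hexa-2,4-dienoate]
Product: 18 5-(triisopropylsilyloxy)-3,6-bis[4-(triisopropylsilyloxy)phenyl]benzene-1,2,4-triyl tris[(2Z)-3-[(2S,3S)-3-methyloxiran-2-yl]prop-2-enoate]
Conditions: 1,2:4,5-di-O-isopropylidene-β-L-erythro-2,3-hexodiulo-2,6-pyranose (3 equiv per C4=C5 bond, in portions), 2KHSO5·KHSO4·K2SO4, NaHCO3, Bu4NHSO4, MeCN/CH2(OMe)2/aq. Na2H2EDTA (disodium dihydrogen ethylenediaminetetraacetate), 0 °C, pH 8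
Reagents that add atoms: potassium peroxymonosulfate (KHSO5) [K+].[O-]S(=O)(=O)OO
Why: KHSO5 adds to the carbonyl group of the L-ketone and the adduct closes to a chiral dioxirane, which hands one oxygen atom to each C4=C5 bond in a concerted, spiro-oriented transition state and returns the ketone; the closest known reaction type is the Shi epoxidation of conjugated dienoates (sorbate esters) at the distal double bond to give vinyl epoxides. Each of the three oxirane rings closes by this one-step [2+1] oxygen-atom transfer with both C–O bonds formed on the same face, so the 4E geometry becomes the trans relationship of C4 and C5. The absolute configuration at the six new centres is reagent-controlled: the D-fructose-derived ketone gives (R,R)-epoxides from trans-disubstituted alkenes, so its mirror image of the L series should attack the opposite face and give (4S,5S) in every chain. Site selectivity between C4=C5 and C2=C3 is needed and is secured by the ester group, which makes the Z-configured C2=C3 bond too electron-poor for the electrophilic dioxirane. Chemoselectivity is secured by the hydrogencarbonate buffer at pH 8, at which the hindered aryl esters should not hydrolyse (the ketone is then used in excess because it is slowly lost by Baeyer–Villiger oxidation), and by the three silyl ethers that mask the oxidisable phenols. Because the three dienoates are identical and far apart they should react independently, so the all-(4S,5S) isomer should dominate, its mirror image is statistically suppressed, and isomers with one inverted oxirane are removed after step 13.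

Step 13
Reactants: 18 5-(triisopropylsilyloxy)-3,6-bis[4-(triisopropylsilyloxy)phenyl]benzene-1,2,4-triyl tris[(2Z)-3-[(2S,3S)-3-methyloxiran-2-yl]prop-2-enoate]
Product: 19 5-hydroxy-3,6-bis(4-hydroxyphenyl)benzene-1,2,4-triyl tris[(2Z)-3-[(2S,3S)-3-methyloxiran-2-yl]prop-2-enoate] (CNP0278429.1)
Conditions: Bu4NF, AcOH (1:1), THF, 0 °C; chromatography, preparative HPLC if needed
Reagents that add atoms: none
Why: Fluoride-induced cleavage of the three aryl silyl ethers, buffered with acetic acid so that each phenoxide is protonated at once and neither ester cleavage nor acid-promoted opening or lactonisation of the Z-configured epoxy enoates should occur, a shift of an acyl group from O4 to the freed O5 only regenerating 19.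

## Compound list

1 | (E)-but-2-enal (crotonaldehyde) | C/C=C/C=O | starting material
2 | methyl bis(2,2,2-trifluoroethyl)phosphonoacetate | COC(=O)CP(=O)(OCC(F)(F)F)OCC(F)(F)F | starting material
3 | methyl (2Z,4E)-hexa-2,4-dienoate | C/C=C/C=C\C(=O)OC | intermediate
4 | lithium (2Z,4E)-hexa-2,4-dienoate | C/C=C/C=C\C(=O)[O-].[Li+] | intermediate
5 | (2Z,4E)-hexa-2,4-dienoic acid | C/C=C/C=C\C(=O)O | intermediate
6 | 4-(4,4,5,5-tetramethyl-1,3,2-dioxaborolan-2-yl)phenol (4-hydroxyphenylboronic acid pinacol ester) | CC1(C)OB(OC1(C)C)c1ccc(O)cc1 | starting material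
7 | triisopropyl[4-(4,4,5,5-tetramethyl-1,3,2-dioxaborolan-2-yl)phenoxy]silane | CC(C)[Si](Oc1ccc(cc1)B1OC(C)(C)C(C)(C)O1)(C(C)C)C(C)C | intermediate
8 | 2,3,5,6-tetrabromo-1,4-benzoquinone (bromanil) | O=C1C(Br)=C(Br)C(=O)C(Br)=C1Br | starting material
9 | 2,5-dibromo-3,6-bis[(4-methoxybenzyl)oxy]-1,4-benzoquinone | O=C1C(OCc2ccc(OC)cc2)=C(Br)C(=O)C(OCc2ccc(OC)cc2)=C1Br | intermediate
10 | 2,5-bis[(4-methoxybenzyl)oxy]-3,6-bis[4-(triisopropylsilyloxy)phenyl]-1,4-benzoquinone | O=C1C(OCc2ccc(OC)cc2)=C(c2ccc(O[Si](C(C)C)(C(C)C)C(C)C)cc2)C(=O)C(OCc2ccc(OC)cc2)=C1c1ccc(O[Si](C(C)C)(C(C)C)C(C)C)cc1 | intermediate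
11 | sodium 4-[(4-methoxybenzyl)oxy]-3,6-dioxo-2,5-bis[4-(triisopropylsilyloxy)phenyl]cyclohexa-1,4-dien-1-olate (sodium salt of 12) | [Na+].[O-]C1=C(c2ccc(O[Si](C(C)C)(C(C)C)C(C)C)cc2)C(=O)C(OCc2ccc(OC)cc2)=C(c2ccc(O[Si](C(C)C)(C(C)C)C(C)C)cc2)C1=O | intermediate
12 | 2-hydroxy-5-[(4-methoxybenzyl)oxy]-3,6-bis[4-(triisopropylsilyloxy)phenyl]-1,4-benzoquinone | OC1=C(c2ccc(O[Si](C(C)C)(C(C)C)C(C)C)cc2)C(=O)C(OCc2ccc(OC)cc2)=C(c2ccc(O[Si](C(C)C)(C(C)C)C(C)C)cc2)C1=O | intermediate
13 | 2-[(4-methoxybenzyl)oxy]-5-(triisopropylsilyloxy)-3,6-bis[4-(triisopropylsilyloxy)phenyl]-1,4-benzoquinone | CC(C)[Si](OC1=C(c2ccc(O[Si](C(C)C)(C(C)C)C(C)C)cc2)C(=O)C(OCc2ccc(OC)cc2)=C(c2ccc(O[Si](C(C)C)(C(C)C)C(C)C)cc2)C1=O)(C(C)C)C(C)C | intermediate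
14 | 2-[(4-methoxybenzyl)oxy]-5-(triisopropylsilyloxy)-3,6-bis[4-(triisopropylsilyloxy)phenyl]benzene-1,4-diol | Oc1c(OCc2ccc(OC)cc2)c(-c2ccc(O[Si](C(C)C)(C(C)C)C(C)C)cc2)c(O)c(O[Si](C(C)C)(C(C)C)C(C)C)c1-c1ccc(O[Si](C(C)C)(C(C)C)C(C)C)cc1 | intermediate
15 | 2-[(4-methoxybenzyl)oxy]-5-(triisopropylsilyloxy)-3,6-bis[4-(triisopropylsilyloxy)phenyl]-1,4-phenylene bis[(2Z,4E)-hexa-2,4-dienoate] | C/C=C/C=C\C(=O)Oc1c(OCc2ccc(OC)cc2)c(-c2ccc(O[Si](C(C)C)(C(C)C)C(C)C)cc2)c(OC(=O)/C=C\C=C\C)c(O[Si](C(C)C)(C(C)C)C(C)C)c1-c1ccc(O[Si](C(C)C)(C(C)C)C(C)C)cc1 | intermediate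
16 | 2-hydroxy-5-(triisopropylsilyloxy)-3,6-bis[4-(triisopropylsilyloxy)phenyl]-1,4-phenylene bis[(2Z,4E)-hexa-2,4-dienoate] | C/C=C/C=C\C(=O)Oc1c(O)c(-c2ccc(O[Si](C(C)C)(C(C)C)C(C)C)cc2)c(OC(=O)/C=C\C=C\C)c(O[Si](C(C)C)(C(C)C)C(C)C)c1-c1ccc(O[Si](C(C)C)(C(C)C)C(C)C)cc1 | intermediate
17 | 5-(triisopropylsilyloxy)-3,6-bis[4-(triisopropylsilyloxy)phenyl]benzene-1,2,4-triyl tris[(2Z,4E)-hexa-2,4-dienoate] | C/C=C/C=C\C(=O)Oc1c(OC(=O)/C=C\C=C\C)c(-c2ccc(O[Si](C(C)C)(C(C)C)C(C)C)cc2)c(OC(=O)/C=C\C=C\C)c(O[Si](C(C)C)(C(C)C)C(C)C)c1-c1ccc(O[Si](C(C)C)(C(C)C)C(C)C)cc1 | intermediate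
18 | 5-(triisopropylsilyloxy)-3,6-bis[4-(triisopropylsilyloxy)phenyl]benzene-1,2,4-triyl tris[(2Z)-3-[(2S,3S)-3-methyloxiran-2-yl]prop-2-enoate] | C[C@@H]1O[C@H]1/C=C\C(=O)Oc1c(OC(=O)/C=C\[C@@H]2O[C@H]2C)c(-c2ccc(O[Si](C(C)C)(C(C)C)C(C)C)cc2)c(OC(=O)/C=C\[C@@H]2O[C@H]2C)c(O[Si](C(C)C)(C(C)C)C(C)C)c1-c1ccc(O[Si](C(C)C)(C(C)C)C(C)C)cc1 | intermediate
19 | 5-hydroxy-3,6-bis(4-hydroxyphenyl)benzene-1,2,4-triyl tris[(2Z)-3-[(2S,3S)-3-methyloxiran-2-yl]prop-2-enoate] (CNP0278429.1) | C[C@@H]1O[C@H]1/C=C\C(=O)Oc1c(OC(=O)/C=C\[C@@H]2O[C@H]2C)c(-c2ccc(O)cc2)c(OC(=O)/C=C\[C@@H]2O[C@H]2C)c(O)c1-c1ccc(O)cc1 | target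

## Step count and risks

Total step count: 13. Longest linear sequence: 10 steps (8 → 19, steps 4 to 13).

Steps most likely to fail:

1. Step 12. Oxygen transfer may stay incomplete or be poorly face-selective at one of the three chains, which multiplies into diastereomers that are hard to separate. The lipophilic substrate may also dissolve poorly in the aqueous medium, and the aryl esters may slowly hydrolyse during the long exposure to the buffered oxidant. The fallback moves the epoxidation onto the single chain, where conversion and enantiomeric purity can be checked before the core is committed. It sets out from ester 3. Shi epoxidation of 3 with a catalytic amount of the same L-ketone under K2CO3-buffered conditions (pH about 10.5, which a methyl ester tolerates) should give methyl (2Z,4S,5S)-4,5-epoxyhex-2-enoate F1. Cleavage of the methyl ester with KOSiMe3 in THF should give potassium (2Z,4S,5S)-4,5-epoxyhex-2-enoate F2 without acidic work-up. For the core, quinone 13 is hydrogenated without pyridine (H2, Pd/C, EtOAc), so that the quinone is reduced and the 4-methoxybenzyl ether is hydrogenolysed, giving 5-(triisopropylsilyloxy)-3,6-bis[4-(triisopropylsilyloxy)phenyl]benzene-1,2,4-triol F3. F2 is activated at once with 2,4,6-trichlorobenzoyl chloride, and the mixed anhydride acylates the three hydroxy groups of F3 (4-(dimethylamino)pyridine, toluene, 0 °C; Yamaguchi esterification). The fallback comes back to the route at 18.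

2. Step 9. The activated acid may isomerise from 2Z to 2E through reversible conjugate addition of the acyl-transfer catalyst, and acylation may stall at the two hindered hydroquinone oxygens. The fallback builds the diene on the core by cross-coupling. It sets out from hydroquinone 14, which is esterified with commercial (Z)-3-iodoacrylic acid (DCC, catalytic 4-(dimethylamino)pyridine, CH2Cl2, 0 °C) to give 2-[(4-methoxybenzyl)oxy]-5-(triisopropylsilyloxy)-3,6-bis[4-(triisopropylsilyloxy)phenyl]-1,4-phenylene bis[(Z)-3-iodoprop-2-enoate] F4. A twofold Stille coupling with (E)-tributyl(prop-1-en-1-yl)stannane (Pd2(dba)3, dba = dibenzylideneacetone, AsPh3, DMF, rt) should proceed with retention at both alkenes and comes back to the route at 15.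

3. Step 7. The silyl group may be lost by hydrolysis from the vinylogous silyl ester before the quinone is reduced, or step 6 may over-hydrolyse; either erases the differentiation of the core oxygens. The fallback gives up the differentiation at the quinone stage for a statistical one at the diester stage. It sets out from quinone 10, which is hydrogenated in the presence of pyridine (H2, Pd/C, EtOAc) to 2,5-bis[(4-methoxybenzyl)oxy]-3,6-bis[4-(triisopropylsilyloxy)phenyl]benzene-1,4-diol F5. Steglich esterification with acid 5 should give 2,5-bis[(4-methoxybenzyl)oxy]-3,6-bis[4-(triisopropylsilyloxy)phenyl]-1,4-phenylene bis[(2Z,4E)-hexa-2,4-dienoate] F6. Both benzylic ethers are then cleaved (CF3CO2H, 1,3-dimethoxybenzene, CH2Cl2, 0 °C) to give 2,5-dihydroxy-3,6-bis[4-(triisopropylsilyloxy)phenyl]-1,4-phenylene bis[(2Z,4E)-hexa-2,4-dienoate] F7. F7 is treated with one equivalent of iPr3SiOTf and 2,6-lutidine in CH2Cl2 at −78 °C. Its two hydroxy groups are equivalent, so the mono-silyl ether is a single compound, separated from recovered diol and the bis-silyl ether. The fallback comes back to the route at 16.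

## Further compounds

F1 | step 12 | methyl (2Z,4S,5S)-4,5-epoxyhex-2-enoate | C[C@@H]1O[C@H]1/C=C\C(=O)OC
F2 | step 12 | potassium (2Z,4S,5S)-4,5-epoxyhex-2-enoate | C[C@@H]1O[C@H]1/C=C\C(=O)[O-].[K+]
F3 | step 12 | 5-(triisopropylsilyloxy)-3,6-bis[4-(triisopropylsilyloxy)phenyl]benzene-1,2,4-triol | Oc1c(O)c(-c2ccc(O[Si](C(C)C)(C(C)C)C(C)C)cc2)c(O)c(O[Si](C(C)C)(C(C)C)C(C)C)c1-c1ccc(O[Si](C(C)C)(C(C)C)C(C)C)cc1
F4 | step 9 | 2-[(4-methoxybenzyl)oxy]-5-(triisopropylsilyloxy)-3,6-bis[4-(triisopropylsilyloxy)phenyl]-1,4-phenylene bis[(Z)-3-iodoprop-2-enoate] | I/C=C\C(=O)Oc1c(OCc2ccc(OC)cc2)c(-c2ccc(O[Si](C(C)C)(C(C)C)C(C)C)cc2)c(OC(=O)/C=C\I)c(O[Si](C(C)C)(C(C)C)C(C)C)c1-c1ccc(O[Si](C(C)C)(C(C)C)C(C)C)cc1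
F5 | step 7 | 2,5-bis[(4-methoxybenzyl)oxy]-3,6-bis[4-(triisopropylsilyloxy)phenyl]benzene-1,4-diol | Oc1c(OCc2ccc(OC)cc2)c(-c2ccc(O[Si](C(C)C)(C(C)C)C(C)C)cc2)c(O)c(OCc2ccc(OC)cc2)c1-c1ccc(O[Si](C(C)C)(C(C)C)C(C)C)cc1
F6 | step 7 | 2,5-bis[(4-methoxybenzyl)oxy]-3,6-bis[4-(triisopropylsilyloxy)phenyl]-1,4-phenylene bis[(2Z,4E)-hexa-2,4-dienoate] | C/C=C/C=C\C(=O)Oc1c(OCc2ccc(OC)cc2)c(-c2ccc(O[Si](C(C)C)(C(C)C)C(C)C)cc2)c(OC(=O)/C=C\C=C\C)c(OCc2ccc(OC)cc2)c1-c1ccc(O[Si](C(C)C)(C(C)C)C(C)C)cc1
F7 | step 7 | 2,5-dihydroxy-3,6-bis[4-(triisopropylsilyloxy)phenyl]-1,4-phenylene bis[(2Z,4E)-hexa-2,4-dienoate] | C/C=C/C=C\C(=O)Oc1c(O)c(-c2ccc(O[Si](C(C)C)(C(C)C)C(C)C)cc2)c(OC(=O)/C=C\C=C\C)c(O)c1-c1ccc(O[Si](C(C)C)(C(C)C)C(C)C)cc1
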